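**Plan**

- Retrosynthesis (labdane locants, see remark): the acetate and a silyl group come off; the ring oxygen is taken out of the C8–O–C15 link (Baeyer–Villiger in reverse) to leave a cycloheptanone; the resulting 6-6-7 carbocycle is cut at C8–C9 and at C11–C12.
- Enabling feature: C9–C11 is a two-carbon bridge between the fully substituted ring-fusion carbon C8 of ring B and C12 of the medium ring, so a vinyl group on the quaternary C10 of ring A can be spanned by one radical relay that starts at C8 and ends on a C12=C13 acceptor.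
- Forward: ring A by asymmetric conjugate addition/aldol on 2,4,4-trimethylcyclohexenone; the C5 chain is grown into a 2-substituted acrolein and then an α-methylene-γ-butyrolactone; one radical bicyclization closes ring B and the seven-membered ring; oxygen insertion and lactone reduction give the oxocane.
- Stereochemistry: C5 from the copper catalyst, C10 from anti trapping of the enolate, C15 (temporary) from the chromium catalyst; C9, C8 and C13 arise in the key step (chair, sterics, bridged-lactone relay from C15); the C8–O bond forms with retention in the Baeyer–Villiger step.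

Key step: step 7

Remark: all compounds carry the labdane locants of the target: decalin C1–C10 (C4 gem-dimethyl, C10 methyl C20), C8 (methyl C17, ring oxygen), chain C9–C11–C12–C13(–C16H2OAc)–C14–C15–O; β is the face of C20.

**Route**

Step 1
Reactants: 1 2,4,4-trimethylcyclohex-2-en-1-one; 2 2-(3-chloropropyl)-1,3-dioxolane
Product: 5 (2S,3S)-3-[3-(1,3-dioxolan-2-yl)propyl]-2-(1-hydroxyethyl)-2,4,4-trimethylcyclohexan-1-one (carbinol epimers), via Grignard reagent 3 (not isolated), via magnesium enolate 4 (not isolated)
Conditions: Mg, THF, 50 °C; then CuBr·SMe2 (5 mol %), chiral ferrocenyl diphosphine (Josiphos type), 1, t-BuOMe, −78 °C; then CH3CHO, −78 to −30 °C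
Reagents that add atoms: acetaldehyde, CC=O
Why: Copper-catalysed asymmetric conjugate addition of the Grignard reagent followed by aldol trapping of the magnesium enolate; the chiral copper–phosphine complex chooses the enone face (C5), and acetaldehyde enters anti to the new C5 chain, so the future vinyl carbon on C10 is trans to the side chain.

Step 2
Reactants: 5 (2S,3S)-3-[3-(1,3-dioxolan-2-yl)propyl]-2-(1-hydroxyethyl)-2,4,4-trimethylcyclohexan-1-one
Product: 6 (2R,3S)-3-[3-(1,3-dioxolan-2-yl)propyl]-2-ethenyl-2,4,4-trimethylcyclohexan-1-one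
Conditions: Burgess reagent (MeO2C–N(−)–SO2–N(+)Et3), benzene, 50 °C
Reagents that add atoms: none
Why: Burgess dehydration (syn elimination of the sulfamate ester) can only take a hydrogen from the methyl group because C10 is quaternary, so both carbinol epimers converge on the vinyl group without touching C5 or C10.

Step 3
Reactants: 6 (2R,3S)-3-[3-(1,3-dioxolan-2-yl)propyl]-2-ethenyl-2,4,4-trimethylcyclohexan-1-one
Product: 8 2-{3-[(1S,2R)-2-ethenyl-2,6,6-trimethylcyclohexyl]propyl}-1,3-dioxolane, via hydrazone 7 (not isolated)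
Conditions: N2H4·H2O, KOH, diethylene glycol, 130 °C then 200 °C, under argon
Reagents that add atoms: none
Why: Wolff–Kishner reduction (Huang-Minlon conditions) removes the C1 carbonyl; C10 has no hydrogen, so neither epimerization nor alkene migration is possible, and the acetal is stable to base.

Step 4
Reactants: 8 2-{3-[(1S,2R)-2-ethenyl-2,6,6-trimethylcyclohexyl]propyl}-1,3-dioxolane
Product: 9 4-[(1S,2R)-2-ethenyl-2,6,6-trimethylcyclohexyl]butanal
Conditions: 2 M HCl, THF, rt
Reagents that add atoms: water, O
Why: Acid-catalysed acetal hydrolysis frees the aldehyde; the isolated vinyl group on a quaternary carbon should be inert to dilute acid at room temperature.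

Step 5
Reactants: 9 4-[(1S,2R)-2-ethenyl-2,6,6-trimethylcyclohexyl]butanal
Product: 10 4-[(1S,2R)-2-ethenyl-2,6,6-trimethylcyclohexyl]-2-methylidenebutanal
Conditions: 37% aq. CH2O, pyrrolidine (10 mol %), EtCO2H (10 mol %), i-PrOH, 45 °C
Reagents that add atoms: formaldehyde, C=O
Why: Amine-catalysed Mannich condensation/elimination (α-methylenation of an aldehyde) gives the 2-substituted acrolein and brings in the carbon that becomes the C8 methyl (C17).

Step 6
Reactants: 10 4-[(1S,2R)-2-ethenyl-2,6,6-trimethylcyclohexyl]-2-methylidenebutanal; 11 methyl 2-(bromomethyl)prop-2-enoate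
Product: 14 (5R)-5-{4-[(1S,2R)-2-ethenyl-2,6,6-trimethylcyclohexyl]but-1-en-2-yl}-3-methylideneoxolan-2-one, via silyl ether 12 (not isolated), via hydroxy ester 13 (not isolated)
Conditions: CrCl2 (10 mol %), chiral carbazole bis(oxazoline) ligand, Mn powder, Me3SiCl, THF, rt; then 1 M HCl, THF; then p-TsOH (cat.), CH2Cl2, rt
Reagents that add atoms: none
Why: Catalytic asymmetric Nozaki–Hiyama–Kishi-type 2-(alkoxycarbonyl)allylation of the enal followed by acid lactonization; the chiral chromium allyl species sets the temporary C15 centre (R) by catalyst control, because the nearest stereocentre is five bonds away.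

Step 7
Reactants: 14 (5R)-5-{4-[(1S,2R)-2-ethenyl-2,6,6-trimethylcyclohexyl]but-1-en-2-yl}-3-methylideneoxolan-2-one
Product: 15 (5S,8R,9R,10S,13R,15R)-bridged lactone: trans-fused 4,4,8,10-tetramethyldecalin carrying the cycloheptane C8–C15–C14–C13–C12–C11–C9 and the γ-lactone O–C16(=O) that spans C15 (oxygen) and C13 (carbonyl)
Conditions: Fe(acac)3 (30 mol %), PhSiH3 (slow addition), EtOH/HOCH2CH2OH 5:1, 0.005 M, 60 °C
Reagents that add atoms: none
Why: Proposed new method: hydrogen-atom transfer from the iron hydride to the CH2 terminus of the 1,1-disubstituted alkene makes the C17 methyl and the tertiary C8 radical, which closes ring B by 6-exo-trig attack on C9 of the vinyl group; the C11 radical then closes the seven-membered ring by 7-endo-trig Giese addition to C12 of the α-methylene lactone, and the α-acyl radical at C13 is reduced and protonated. The closest known reaction types are the iron-hydride reductive olefin–olefin coupling (intramolecular Giese cyclization) and the stannane-mediated tandem 6-exo/7-endo radical cyclization; new is that the first acceptor is an unactivated vinyl group on a quaternary carbon. C9 is set by the chair transition state held by the trans-diequatorial chains on ring A (C11 equatorial); C8 by sterics, since the branched lactone carbon C15 should take the equatorial site and leave the new methyl axial, syn to C20; C13 by the bridged lactone, whose C15 centre allows only the cis 1,3-bridge, so the hydrogen can only enter from outside. The step needs hydrogen-atom transfer at the 1,1-disubstituted alkene and not at the vinyl group or the lactone alkene, and 6-exo before 7-endo; the disubstituted alkene is the most reactive acceptor of the hydrogen atom, the vinyl group has no allylic hydrogen, and direct attack of C8 on the lactone alkene would be a 5-endo or 4-exo closure. High dilution and slow silane addition should keep the tertiary radical alive long enough for the first ring closure.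

Step 8
Reactants: 15 (5S,8R,9R,10S,13R,15R)-bridged lactone
Product: 16 (5S,8R,9R,10S,13R,15R)-diol: the same 6-6-7 carbocycle with 15-OH and 13-CH2OH (cis)
Conditions: LiAlH4, THF, 0 °C to rt
Reagents that add atoms: none
Why: Hydride reduction of the γ-lactone opens the bridge to the diol without touching a stereocentre and exposes the C15 carbinol and the C16 primary alcohol.

Step 9
Reactants: 16 (5S,8R,9R,10S,13R,15R)-diol
Product: 17 16-O-(tert-butyldiphenylsilyl) ether of diol 16
Conditions: t-BuPh2SiCl, imidazole, CH2Cl2, 0 °C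
Reagents that add atoms: tert-butyl(chloro)diphenylsilane, CC(C)(C)[Si](Cl)(c1ccccc1)c1ccccc1
Why: Selective silylation: the bulky silyl chloride should react only with the primary alcohol, because the secondary C15–OH is flanked by the quaternary C8.

Step 10
Reactants: 17 16-O-(tert-butyldiphenylsilyl) ether of diol 16
Product: 18 (5S,8R,9R,10S,13R)-cycloheptanone: C15 ketone on the 6-6-7 carbocycle with 13-CH2OSi(t-Bu)Ph2
Conditions: Dess–Martin periodinane, CH2Cl2, rt
Reagents that add atoms: none
Why: Dess–Martin oxidation of the hindered secondary alcohol gives the ketone and deletes the temporary C15 stereocentre after it has relayed its configuration to C13, which is not α to the carbonyl and cannot epimerize.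

Step 11
Reactants: 18 (5S,8R,9R,10S,13R)-cycloheptanone
Product: 19 (5S,8R,9R,10S,13R)-eight-membered lactone: oxocan-2-one with O between C8 and C15 and C15=O
Conditions: mCPBA, CH2Cl2, 0 °C to rt
Reagents that add atoms: 3-chloroperoxybenzoic acid, OOC(=O)c1cccc(Cl)c1
Why: Baeyer–Villiger oxidation: the fully substituted C8 migrates in preference to the C14 methylene and with retention, so the oxygen is inserted between C15 and C8 on the α-face and the seven-membered ketone becomes the eight-membered lactone.

Step 12
Reactants: 19 (5S,8R,9R,10S,13R)-eight-membered lactone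
Product: 21 15-acetoxy oxocane (C15 epimers) with 13-CH2OSi(t-Bu)Ph2, via aluminium hemiacetal 20 (not isolated)
Conditions: i-Bu2AlH, CH2Cl2, −78 °C; then pyridine, DMAP, Ac2O, −78 °C to rt
Reagents that add atoms: acetic anhydride, CC(=O)OC(C)=O
Why: Reductive acetylation of the lactone (one hydride at −78 °C, then trapping of the aluminium hemiacetal with acetic anhydride before it can open) gives the α-acetoxy ether, a stable precursor of the ring oxocarbenium ion.

Step 13
Reactants: 21 15-acetoxy oxocane
Product: 22 (5S,8R,9R,10S,13R)-8,15-epoxylabdan-16-yl tert-butyldiphenylsilyl ether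
Conditions: Et3SiH, BF3·OEt2, CH2Cl2, −78 °C
Reagents that add atoms: none
Why: Ionic reduction: BF3·OEt2 ionizes the anomeric acetate to the ring oxocarbenium ion, which triethylsilane reduces to the oxocane; at −78 °C the tertiary C8–O bond should survive.

Step 14
Reactants: 22 (5S,8R,9R,10S,13R)-8,15-epoxylabdan-16-yl tert-butyldiphenylsilyl ether
Product: 23 (5S,8R,9R,10S,13R)-8,15-epoxylabdan-16-ol
Conditions: Bu4NF, THF, rt
Reagents that add atoms: none
Why: Fluoride-mediated desilylation frees the primary alcohol and leaves the cyclic ether untouched.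

Step 15
Reactants: 23 (5S,8R,9R,10S,13R)-8,15-epoxylabdan-16-ol
Product: 24 (5S,8R,9R,10S,13R)-8,15-epoxylabdan-16-yl acetate (CNP0152986.1)
Conditions: Ac2O, pyridine, DMAP (cat.), CH2Cl2, rt
Reagents that add atoms: acetic anhydride, CC(=O)OC(C)=O
Why: Acetylation of the primary alcohol with nucleophilic catalysis by DMAP should give the target.

**Compound list**

1 | 2,4,4-trimethylcyclohex-2-en-1-one | CC1=CC(C)(C)CCC1=O | starting material
2 | 2-(3-chloropropyl)-1,3-dioxolane | ClCCCC1OCCO1 | starting material
3 | [3-(1,3-dioxolan-2-yl)propyl]magnesium chloride | Cl[Mg]CCCC1OCCO1 | intermediate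
4 | chloromagnesium enolate of (3S)-3-[3-(1,3-dioxolan-2-yl)propyl]-2,4,4-trimethylcyclohexan-1-one | O1CCOC1CCC[C@H]2C(C)(C)CCC(O[Mg]Cl)=C2C | intermediate
5 | (2S,3S)-3-[3-(1,3-dioxolan-2-yl)propyl]-2-(1-hydroxyethyl)-2,4,4-trimethylcyclohexan-1-one (carbinol epimers) | O1CCOC1CCC[C@H]2C(C)(C)CCC(=O)[C@]2(C)C(C)O | intermediate
6 | (2R,3S)-3-[3-(1,3-dioxolan-2-yl)propyl]-2-ethenyl-2,4,4-trimethylcyclohexan-1-one | O1CCOC1CCC[C@H]2C(C)(C)CCC(=O)[C@]2(C)C=C | intermediate
7 | hydrazone of 6 | O1CCOC1CCC[C@H]2C(C)(C)CCC(=NN)[C@]2(C)C=C | intermediate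
8 | 2-{3-[(1S,2R)-2-ethenyl-2,6,6-trimethylcyclohexyl]propyl}-1,3-dioxolane | O1CCOC1CCC[C@H]2C(C)(C)CCC[C@]2(C)C=C | intermediate
9 | 4-[(1S,2R)-2-ethenyl-2,6,6-trimethylcyclohexyl]butanal | O=CCCC[C@H]1C(C)(C)CCC[C@]1(C)C=C | intermediate
10 | 4-[(1S,2R)-2-ethenyl-2,6,6-trimethylcyclohexyl]-2-methylidenebutanal | O=CC(=C)CC[C@H]1C(C)(C)CCC[C@]1(C)C=C | intermediate
11 | methyl 2-(bromomethyl)prop-2-enoate | C=C(CBr)C(=O)OC | starting material
12 | methyl (4R)-7-[(1S,2R)-2-ethenyl-2,6,6-trimethylcyclohexyl]-2,5-dimethylidene-4-(trimethylsilyloxy)heptanoate | COC(=O)C(=C)C[C@@H](O[Si](C)(C)C)C(=C)CC[C@H]1C(C)(C)CCC[C@]1(C)C=C | intermediate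
13 | methyl (4R)-7-[(1S,2R)-2-ethenyl-2,6,6-trimethylcyclohexyl]-4-hydroxy-2,5-dimethylideneheptanoate | COC(=O)C(=C)C[C@@H](O)C(=C)CC[C@H]1C(C)(C)CCC[C@]1(C)C=C | intermediate
14 | (5R)-5-{4-[(1S,2R)-2-ethenyl-2,6,6-trimethylcyclohexyl]but-1-en-2-yl}-3-methylideneoxolan-2-one | C=C1C(=O)O[C@H](C1)C(=C)CC[C@H]2C(C)(C)CCC[C@]2(C)C=C | intermediate
15 | (5S,8R,9R,10S,13R,15R)-bridged lactone (6-6-7 carbocycle, γ-lactone from C15–O to C13–C16=O) | O=C1O[C@H]4[C@]2(C)CC[C@H]3C(C)(C)CCC[C@]3(C)[C@H]2CC[C@@H]1C4 | intermediate
16 | (5S,8R,9R,10S,13R,15R)-diol (15-OH, 13-CH2OH on the 6-6-7 carbocycle) | OC[C@H]1C[C@@H](O)[C@]2(C)CC[C@H]3C(C)(C)CCC[C@]3(C)[C@H]2CC1 | intermediate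
17 | 16-O-(tert-butyldiphenylsilyl) ether of diol 16 | CC(C)(C)[Si](OC[C@H]1C[C@@H](O)[C@]2(C)CC[C@H]3C(C)(C)CCC[C@]3(C)[C@H]2CC1)(c1ccccc1)c1ccccc1 | intermediate
18 | (5S,8R,9R,10S,13R)-cycloheptanone (C15=O, 13-CH2OSi(t-Bu)Ph2) | CC(C)(C)[Si](OC[C@H]1CC(=O)[C@]2(C)CC[C@H]3C(C)(C)CCC[C@]3(C)[C@H]2CC1)(c1ccccc1)c1ccccc1 | intermediate
19 | (5S,8R,9R,10S,13R)-eight-membered lactone (O between C8 and C15, C15=O) | CC(C)(C)[Si](OC[C@H]1CC(=O)O[C@]2(C)CC[C@H]3C(C)(C)CCC[C@]3(C)[C@H]2CC1)(c1ccccc1)c1ccccc1 | intermediate
20 | diisobutylaluminium hemiacetal of lactone 19 | CC(C)(C)[Si](OC[C@H]1CC(O[Al](CC(C)C)CC(C)C)O[C@]2(C)CC[C@H]3C(C)(C)CCC[C@]3(C)[C@H]2CC1)(c1ccccc1)c1ccccc1 | intermediate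
21 | 15-acetoxy oxocane (C15 epimers), 16-O-silyl | CC(C)(C)[Si](OC[C@H]1CC(OC(C)=O)O[C@]2(C)CC[C@H]3C(C)(C)CCC[C@]3(C)[C@H]2CC1)(c1ccccc1)c1ccccc1 | intermediate
22 | (5S,8R,9R,10S,13R)-8,15-epoxylabdan-16-yl tert-butyldiphenylsilyl ether | CC(C)(C)[Si](OC[C@H]1CCO[C@]2(C)CC[C@H]3C(C)(C)CCC[C@]3(C)[C@H]2CC1)(c1ccccc1)c1ccccc1 | intermediate
23 | (5S,8R,9R,10S,13R)-8,15-epoxylabdan-16-ol | OC[C@H]1CCO[C@]2(C)CC[C@H]3C(C)(C)CCC[C@]3(C)[C@H]2CC1 | intermediate
24 | (5S,8R,9R,10S,13R)-8,15-epoxylabdan-16-yl acetate (CNP0152986.1) | CC(=O)OC[C@H]1CCO[C@]2(C)CC[C@H]3C(C)(C)CCC[C@]3(C)[C@H]2CC1 | target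

**Step count and risks**

Total step count: 15. Longest linear sequence: 15 steps (from 1 or 2 to 24).

Steps most likely to fail:

Step 7. The tertiary C8 radical may be quenched (net hydrogenation of the 1,1-disubstituted alkene) before the slow 6-exo closure onto the hindered, unactivated vinyl carbon, it may attack the vinyl terminus in the 7-endo mode, or the hydrogen atom may go to the lactone alkene instead. The fallback sets out from 14 and uses a stannane chain, in which the radical is made by halogen abstraction and the hydrogen donor can be kept at very low concentration. Markovnikov addition of dry HCl (CH2Cl2, −40 °C) to the 1,1-disubstituted alkene should give (5R)-5-{2-chloro-4-[(1S,2R)-2-ethenyl-2,6,6-trimethylcyclohexyl]butan-2-yl}-3-methylideneoxolan-2-one F1. Slow addition of Bu3SnH with AIBN in refluxing benzene at high dilution (classical tandem 6-exo/7-endo radical cyclization) should then give 15, where the fallback comes back to the route.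

Step 1. Facial selectivity of the copper complex may be poor on the enone with a quaternary γ-carbon, and aldol trapping of the congested tetrasubstituted magnesium enolate may be incomplete (proton quench, retro-aldol). The fallback sets out from 1 and 3 and separates the two events. Conjugate addition in the presence of Me3SiCl should give 2-{3-[(1S)-2,6,6-trimethyl-3-(trimethylsilyloxy)cyclohex-2-en-1-yl]propyl}-1,3-dioxolane F2, which is isolated. A Mukaiyama aldol reaction with acetaldehyde (BF3·OEt2, CH2Cl2, −78 °C), again anti to the C5 chain, should give 5, where the fallback comes back.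

Step 6. Catalyst control at C15 may be insufficient on the α-branched enal, and any C15 epimer is relayed to C13 in step 7. The fallback sets out from 10 and 11 and sets C15 by reduction instead of by C–C bond formation. An indium-mediated Barbier allylation (In, THF/H2O) should give methyl 7-[(1S,2R)-2-ethenyl-2,6,6-trimethylcyclohexyl]-4-hydroxy-2,5-dimethylideneheptanoate F3 as C4 epimers. Dess–Martin oxidation should give methyl 7-[(1S,2R)-2-ethenyl-2,6,6-trimethylcyclohexyl]-2,5-dimethylidene-4-oxoheptanoate F4. Corey–Bakshi–Shibata reduction of this α-methylene ketone (oxazaborolidine enantiomer chosen for 15R, BH3·SMe2) should give 13, which lactonizes to 14 as in step 6.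

Further compounds
F1 | step 7 | (5R)-5-{2-chloro-4-[(1S,2R)-2-ethenyl-2,6,6-trimethylcyclohexyl]butan-2-yl}-3-methylideneoxolan-2-one (C8 epimers) | C=C1C(=O)O[C@H](C1)C(C)(Cl)CC[C@H]2C(C)(C)CCC[C@]2(C)C=C
F2 | step 1 | 2-{3-[(1S)-2,6,6-trimethyl-3-(trimethylsilyloxy)cyclohex-2-en-1-yl]propyl}-1,3-dioxolane | O1CCOC1CCC[C@H]2C(C)(C)CCC(O[Si](C)(C)C)=C2C
F3 | step 6 | methyl 7-[(1S,2R)-2-ethenyl-2,6,6-trimethylcyclohexyl]-4-hydroxy-2,5-dimethylideneheptanoate (C4 epimers) | COC(=O)C(=C)CC(O)C(=C)CC[C@H]1C(C)(C)CCC[C@]1(C)C=C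
F4 | step 6 | methyl 7-[(1S,2R)-2-ethenyl-2,6,6-trimethylcyclohexyl]-2,5-dimethylidene-4-oxoheptanoate | COC(=O)C(=C)CC(=O)C(=C)CC[C@H]1C(C)(C)CCC[C@]1(C)C=C
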